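**Retrosynthetic overview**

1. Locants follow the azulene skeleton: C1=C2, C3 (C(OH)iPr), C3a (ring-fusion CH), C4 (CH–O-acyl), C5, C6 (C(OH)CH3), C7, C8, C8a (ring-fusion C–CH3). Target ⇐ triol 19 (acylation of C4–OH) ⇐ enone 18 (iPr to C3=O) ⇐ ketone 16 (CH3 to C6=O).
2. 16 ⇐ trienyl carbinol 11: H-3a and C4–OH by silicon-tethered syn-hydrosilylation/Tamao oxidation from a sacrificial C3 hydroxyl; C6=O by enol ether hydrolysis; C7–C8 by conjugate reduction; C1=C2 from the C1 ketone via its enol triflate.
3. Bicycle 8 ⇐ diazo ketone 6 by intramolecular Buchner reaction: the five-membered ring closes first (cyclopropanation of the ipso/ortho bond), then the anisole ring is expanded from six to seven atoms (norcaradiene → cycloheptatriene).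
4. Enabling feature: the seven-ring atoms C3a–C4–C5–C6–C7–C8 are a para-disubstituted benzene in disguise (oxygen on C6, para to the fusion carbon C3a). The seventh atom, C8a, is a methyl-bearing quaternary carbon whose five-ring neighbour C1 can be a carbonyl, i.e. an α-methyl acyl carbene; C1–C2–C3 is the tether and the C3 oxygen is benzylic.
5. 6 ⇐ (R)-β-silyloxy acid 4 (asymmetric hydrogenation of β-keto ester 1) + diazoethane.

Key step: step 5

Remark: β is the face of the C8a methyl group, α the opposite face; the target then reads 3β-OH, 3α-iPr, 3aα-H, 4α-O-acyl, 6β-OH, 6α-CH3, 8aβ-CH3.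

**Route**

Step 1
Reactants: 1 ethyl 3-(4-methoxyphenyl)-3-oxopropanoate
Product: 2 ethyl (3R)-3-hydroxy-3-(4-methoxyphenyl)propanoate
Conditions: H2 (50 atm), Ru(II)–(S)-BINAP (0.5 mol %), EtOH, 50 °C
Reagents that add atoms: none
Why: Noyori asymmetric hydrogenation of a β-keto ester, in which hydride transfer within the Ru–BINAP chelate differentiates the ketone faces and the (S)-ligand series is expected to deliver the (R)-benzylic carbinol.

Step 2
Reactants: 2 ethyl (3R)-3-hydroxy-3-(4-methoxyphenyl)propanoate
Product: 3 ethyl (3R)-3-[(tert-butyldimethylsilyl)oxy]-3-(4-methoxyphenyl)propanoate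
Conditions: TBSCl, imidazole, DMF, rt
Reagents that add atoms: tert-butyldimethylsilyl chloride CC(C)(C)[Si](C)(C)Cl
Why: Imidazole-promoted silylation masks the hydroxyl against O–H insertion of the later carbenoid and touches no stereocentre.

Step 3
Reactants: 3 ethyl (3R)-3-[(tert-butyldimethylsilyl)oxy]-3-(4-methoxyphenyl)propanoate
Product: 4 (3R)-3-[(tert-butyldimethylsilyl)oxy]-3-(4-methoxyphenyl)propanoic acid
Conditions: LiOH, THF/MeOH/H2O, 0 °C → rt; then aq. citric acid to pH 5
Reagents that add atoms: lithium hydroxide [Li+].[OH-]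
Why: Ester saponification under mild conditions should avoid β-elimination, and the buffered acidification keeps the p-methoxybenzylic silyl ether intact.

Step 4
Reactants: 4 (3R)-3-[(tert-butyldimethylsilyl)oxy]-3-(4-methoxyphenyl)propanoic acid
Product: 6 (5R)-5-[(tert-butyldimethylsilyl)oxy]-2-diazo-5-(4-methoxyphenyl)pentan-3-one, via mixed isobutyl carbonic anhydride 5 (not isolated)
Conditions: iBuOCOCl, N-methylmorpholine, THF, −15 °C; then CH3CHN2, Et2O, −15 → 0 °C
Reagents that add atoms: diazoethane CC=[N+]=[N-]; isobutyl chloroformate CC(C)COC(Cl)=O (its atoms stay only in 5)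
Why: Acylation of diazoethane by a mixed carbonic anhydride (Arndt–Eistert-type diazo ketone synthesis) should give the α-methyl α-diazo ketone without an acid chloride that could ionise the benzylic silyl ether.

Step 5
Reactants: 6 (5R)-5-[(tert-butyldimethylsilyl)oxy]-2-diazo-5-(4-methoxyphenyl)pentan-3-one
Product: 8 3α-[(tert-butyldimethylsilyl)oxy]-6-methoxy-8aβ-methyl-3,8a-dihydroazulen-1(2H)-one, via norcaradiene 7 (not isolated)
Conditions: Rh2(OAc)4 (1 mol %), CH2Cl2, reflux, slow addition of 6; acid-free work-up
Reagents that add atoms: none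
Why: Rhodium(II) converts the α-methyl α-diazo ketone into an electrophilic carbenoid that cyclopropanates the ipso/ortho bond of the anisyl ring to norcaradiene 7, and disrotatory 6π electrocyclic opening of the C3a–C8 bond then turns the benzene ring into the cycloheptatriene of 8, the carbenoid carbon becoming C8a. The closest known reaction is the intramolecular Buchner reaction of 1-diazo-4-arylbutan-2-ones to 3,8a-dihydroazulen-1(2H)-ones, which also tolerates a methyl group on the diazo carbon. The five-membered ring is closed by the C8a–C3a bond in a 5-exo-type cyclopropanation through the three-atom tether, and the seven-membered ring is not closed but arises by one-carbon expansion of the six-membered arene. The quaternary stereocentre C8a is set by C3: the bulky silyloxy group should take the pseudo-equatorial position in the cyclopropanation transition state and end trans to the C8a methyl (3α-O, 8aβ-CH3). The step needs chemoselectivity for arene addition over 1,2-hydride shift of the carbenoid and over acid-induced rearrangement of 7 to a 2-tetralone, which the electron-rich ring, slow addition and acid-free work-up should secure; regioselectivity is no issue because the para-substituted ring has two equivalent ortho positions.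

Step 6
Reactants: 8 3α-[(tert-butyldimethylsilyl)oxy]-6-methoxy-8aβ-methyl-3,8a-dihydroazulen-1(2H)-one
Product: 9 3α-[(tert-butyldimethylsilyl)oxy]-6-methoxy-8aβ-methyl-3,8a-dihydroazulen-1-yl trifluoromethanesulfonate
Conditions: KHMDS, THF, −78 °C; then PhNTf2, −78 → 0 °C
Reagents that add atoms: N-phenylbis(trifluoromethanesulfonimide) O=S(=O)(N(c1ccccc1)S(=O)(=O)C(F)(F)F)C(F)(F)F
Why: Enolisation can only go towards C2 because C8a is quaternary, and O-sulfonylation of the potassium enolate (enol triflate formation) at −78 °C should outrun β-elimination of the C3 silyloxy group.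

Step 7
Reactants: 9 3α-[(tert-butyldimethylsilyl)oxy]-6-methoxy-8aβ-methyl-3,8a-dihydroazulen-1-yl trifluoromethanesulfonate
Product: 10 3α-[(tert-butyldimethylsilyl)oxy]-6-methoxy-8aβ-methyl-3,8a-dihydroazulene
Conditions: Pd(OAc)2 (5 mol %), PPh3, Bu3N, HCO2H, DMF, 60 °C
Reagents that add atoms: none
Why: Palladium-catalysed formate reduction of the alkenyl triflate replaces OTf by H and leaves the C1=C2 double bond that the target keeps, while the amine-buffered medium spares the enol ether.

Step 8
Reactants: 10 3α-[(tert-butyldimethylsilyl)oxy]-6-methoxy-8aβ-methyl-3,8a-dihydroazulene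
Product: 11 6-methoxy-8aβ-methyl-3,8a-dihydroazulen-3α-ol
Conditions: TBAF, THF, 0 °C; work-up without acid
Reagents that add atoms: none
Why: Fluoride cleavage of the silyl ether under basic, non-ionising conditions frees the C3α hydroxyl as the anchor for the tether, and the doubly allylic alcohol is carried on without exposure to acid.

Step 9
Reactants: 11 6-methoxy-8aβ-methyl-3,8a-dihydroazulen-3α-ol
Product: 14 6-methoxy-8aβ-methyl-3,3a,4,8a-tetrahydroazulene-3α,4α-diol (H-3aα), via dimethylsilyl ether 12 (not isolated), via oxasilolane 13 (not isolated)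
Conditions: (HMe2Si)2NH, rt, then evaporate; Karstedt's catalyst (0.5 mol % Pt), toluene, 60 °C; then 30% H2O2, KF, KHCO3, THF/MeOH, rt
Reagents that add atoms: 1,1,3,3-tetramethyldisilazane C[SiH](C)N[SiH](C)C (silicon stays only in 12 and 13); hydrogen peroxide OO
Why: Intramolecular platinum-catalysed hydrosilylation of the O-dimethylsilyl allylic alcohol (5-endo mode, the only ring size open to the tether, the C1=C2 bond being out of reach) adds Si–H syn across C3a=C4 from the α face on which the C3 oxygen sits, so that H-3a and the C4–Si bond are both α, and Tamao oxidation then converts C–Si into C–OH with retention.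

Step 10
Reactants: 14 6-methoxy-8aβ-methyl-3,3a,4,8a-tetrahydroazulene-3α,4α-diol
Product: 15 3α,4α-dihydroxy-8aβ-methyl-3a,4,5,8a-tetrahydroazulen-6(3H)-one
Conditions: 0.1 M aq. oxalic acid, THF, 0 °C
Reagents that add atoms: water O
Why: Acid hydrolysis of the 2-methoxy-1,3-diene proceeds by protonation at C5 and loss of methanol to the C6 ketone conjugated with C7=C8, and dilute oxalic acid at 0 °C is chosen to avoid dehydration of the β-hydroxy ketone.

Step 11
Reactants: 15 3α,4α-dihydroxy-8aβ-methyl-3a,4,5,8a-tetrahydroazulen-6(3H)-one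
Product: 16 3α,4α-dihydroxy-8aβ-methyl-3a,4,5,7,8,8a-hexahydroazulen-6(3H)-one
Conditions: [(Ph3P)CuH]6 (Stryker's reagent), H2O (2 equiv), THF/benzene, rt
Reagents that add atoms: none
Why: Copper hydride conjugate reduction delivers hydride only to the enone β-carbon C8, so the isolated C1=C2 alkene and the free hydroxyls should survive.

Step 12
Reactants: 16 3α,4α-dihydroxy-8aβ-methyl-3a,4,5,7,8,8a-hexahydroazulen-6(3H)-one
Product: 17 6α,8aβ-dimethyl-3,3a,4,5,6,7,8,8a-octahydroazulene-3α,4α,6β-triol
Conditions: MeMgBr (excess), CeCl3, THF, −78 °C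
Reagents that add atoms: methylmagnesium bromide C[Mg]Br
Why: Organocerium 1,2-addition to an enolisable β-hydroxy ketone, in which the axial C8a methyl lies transannular (1,4) over the β face of C6, so the methyl nucleophile should enter from the α face and leave the new tertiary hydroxyl β.

Step 13
Reactants: 17 6α,8aβ-dimethyl-3,3a,4,5,6,7,8,8a-octahydroazulene-3α,4α,6β-triol
Product: 18 4α,6β-dihydroxy-6α,8aβ-dimethyl-4,5,6,7,8,8a-hexahydroazulen-3(3aH)-one
Conditions: MnO2, CH2Cl2, rt
Reagents that add atoms: none
Why: Manganese dioxide oxidises only the allylic C3 carbinol (the sacrificial stereocentre), leaves the saturated secondary C4–OH and the tertiary C6–OH untouched, and its neutral medium should avoid epimerisation at C3a.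

Step 14
Reactants: 18 4α,6β-dihydroxy-6α,8aβ-dimethyl-4,5,6,7,8,8a-hexahydroazulen-3(3aH)-one
Product: 19 3α-isopropyl-6α,8aβ-dimethyl-3,3a,4,5,6,7,8,8a-octahydroazulene-3β,4α,6β-triol
Conditions: iPrMgCl (excess), CeCl3, THF, −78 → −40 °C
Reagents that add atoms: isopropylmagnesium chloride CC(C)[Mg]Cl
Why: Organocerium 1,2-addition to the cyclopentenone, in which the reagent approaches C3 anti to the adjacent C3a–C4 bond and to the 1,3-related C8a methyl (both β), placing isopropyl α and hydroxyl β, while cerium suppresses enolisation at C3a and β-hydride reduction.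

Step 15
Reactants: 19 3α-isopropyl-6α,8aβ-dimethyl-3,3a,4,5,6,7,8,8a-octahydroazulene-3β,4α,6β-triol; 20 4-acetoxy-3-methoxybenzoic acid
Product: 21 4α-O-(4-acetoxy-3-methoxybenzoyl) ester of 19
Conditions: DCC, DMAP, CH2Cl2, rt
Reagents that add atoms: none
Why: Steglich esterification acylates the only secondary hydroxyl (C4) with retention, the two tertiary hydroxyls being inert under these conditions.

Step 16
Reactants: 21 4α-O-(4-acetoxy-3-methoxybenzoyl) ester of 19
Product: 22 CNP0113302.1 (4α-O-vanilloyl ester of 19)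
Conditions: pyrrolidine, CH2Cl2, 0 °C
Reagents that add atoms: none
Why: Aminolysis of the phenolic acetate by pyrrolidine is much faster than attack on the hindered secondary aroyl ester, so the free phenol should be released without loss or migration of the acyl group.

**Compound list**

1 | ethyl 3-(4-methoxyphenyl)-3-oxopropanoate | CCOC(=O)CC(=O)c1ccc(OC)cc1 | starting material
2 | ethyl (3R)-3-hydroxy-3-(4-methoxyphenyl)propanoate | CCOC(=O)C[C@@H](O)c1ccc(OC)cc1 | intermediate
3 | ethyl (3R)-3-[(tert-butyldimethylsilyl)oxy]-3-(4-methoxyphenyl)propanoate | CCOC(=O)C[C@@H](O[Si](C)(C)C(C)(C)C)c1ccc(OC)cc1 | intermediate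
4 | (3R)-3-[(tert-butyldimethylsilyl)oxy]-3-(4-methoxyphenyl)propanoic acid | OC(=O)C[C@@H](O[Si](C)(C)C(C)(C)C)c1ccc(OC)cc1 | intermediate
5 | mixed anhydride of 4 with isobutyl carbonic acid (not isolated) | CC(C)COC(=O)OC(=O)C[C@@H](O[Si](C)(C)C(C)(C)C)c1ccc(OC)cc1 | intermediate
6 | (5R)-5-[(tert-butyldimethylsilyl)oxy]-2-diazo-5-(4-methoxyphenyl)pentan-3-one | CC(=[N+]=[N-])C(=O)C[C@@H](O[Si](C)(C)C(C)(C)C)c1ccc(OC)cc1 | intermediate
7 | norcaradiene valence isomer of 8 (cyclopropane C3a–C8–C8a, diene C4=C5/C6=C7; not isolated) | O=C1C[C@@H](O[Si](C)(C)C(C)(C)C)[C@@]23C=CC(OC)=C[C@@H]2[C@@]13C | intermediate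
8 | 3α-[(tert-butyldimethylsilyl)oxy]-6-methoxy-8aβ-methyl-3,8a-dihydroazulen-1(2H)-one | O=C1C[C@@H](O[Si](C)(C)C(C)(C)C)C2=CC=C(OC)C=C[C@@]12C | intermediate
9 | 3α-[(tert-butyldimethylsilyl)oxy]-6-methoxy-8aβ-methyl-3,8a-dihydroazulen-1-yl trifluoromethanesulfonate | FC(F)(F)S(=O)(=O)OC1=C[C@@H](O[Si](C)(C)C(C)(C)C)C2=CC=C(OC)C=C[C@@]12C | intermediate
10 | 3α-[(tert-butyldimethylsilyl)oxy]-6-methoxy-8aβ-methyl-3,8a-dihydroazulene | C1=C[C@@H](O[Si](C)(C)C(C)(C)C)C2=CC=C(OC)C=C[C@@]12C | intermediate
11 | 6-methoxy-8aβ-methyl-3,8a-dihydroazulen-3α-ol | C1=C[C@@H](O)C2=CC=C(OC)C=C[C@@]12C | intermediate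
12 | O-dimethylsilyl ether of 11 (not isolated) | C1=C[C@@H](O[SiH](C)C)C2=CC=C(OC)C=C[C@@]12C | intermediate
13 | tricyclic oxasilolane, Si bridging O3 and C4α, H-3aα (not isolated) | C1=C[C@H]2O[Si](C)(C)[C@H]3C=C(OC)C=C[C@]1(C)[C@H]23 | intermediate
14 | 6-methoxy-8aβ-methyl-3,3a,4,8a-tetrahydroazulene-3α,4α-diol (H-3aα) | C1=C[C@@H](O)[C@@H]2[C@@H](O)C=C(OC)C=C[C@@]12C | intermediate
15 | 3α,4α-dihydroxy-8aβ-methyl-3a,4,5,8a-tetrahydroazulen-6(3H)-one | C1=C[C@@H](O)[C@@H]2[C@@H](O)CC(=O)C=C[C@@]12C | intermediate
16 | 3α,4α-dihydroxy-8aβ-methyl-3a,4,5,7,8,8a-hexahydroazulen-6(3H)-one | C1=C[C@@H](O)[C@@H]2[C@@H](O)CC(=O)CC[C@@]12C | intermediate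
17 | 6α,8aβ-dimethyl-3,3a,4,5,6,7,8,8a-octahydroazulene-3α,4α,6β-triol | C1=C[C@@H](O)[C@@H]2[C@@H](O)C[C@](C)(O)CC[C@@]12C | intermediate
18 | 4α,6β-dihydroxy-6α,8aβ-dimethyl-4,5,6,7,8,8a-hexahydroazulen-3(3aH)-one | C1=CC(=O)[C@@H]2[C@@H](O)C[C@](C)(O)CC[C@@]12C | intermediate
19 | 3α-isopropyl-6α,8aβ-dimethyl-3,3a,4,5,6,7,8,8a-octahydroazulene-3β,4α,6β-triol | C1=C[C@@](O)(C(C)C)[C@@H]2[C@@H](O)C[C@](C)(O)CC[C@@]12C | intermediate
20 | 4-acetoxy-3-methoxybenzoic acid | COc1cc(C(=O)O)ccc1OC(C)=O | starting material
21 | 4α-O-(4-acetoxy-3-methoxybenzoyl) ester of 19 | COc1cc(C(=O)O[C@H]2C[C@](C)(O)CC[C@@]3(C)C=C[C@@](O)(C(C)C)[C@H]23)ccc1OC(C)=O | intermediate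
22 | CNP0113302.1, 4α-O-(4-hydroxy-3-methoxybenzoyl) ester of 19 | COc1cc(C(=O)O[C@H]2C[C@](C)(O)CC[C@@]3(C)C=C[C@@](O)(C(C)C)[C@H]23)ccc1O | target

**Step count**

Total steps: 16. Longest linear sequence: 16 steps (1 → 22); acid 20 is purchased.

**Steps most likely to fail**

Step 9. The platinum hydride may add 1,4 or 1,6 across the conjugated methoxytriene instead of 1,2. Closure of the trans-fused oxasilolane may be slow enough for intermolecular hydrosilylation to compete, and the allylic C–Si bond may be protodesilylated during the oxidation. The fallback sets out from 11 and keeps the idea of delivery from the C3α oxygen but changes the element and the metal. Chlorodiphenylphosphine/Et3N should give the C3 diphenylphosphinite F1. A cationic rhodium(I) catalyst with catecholborane, held on the α face by phosphorus, should then add B–H syn across C3a=C4 to the C4α catechol boronate F2. Alkaline hydrogen peroxide should oxidise C–B with retention and P(III) to P(V), giving the C3 diphenylphosphinate of the diol F3. KOH in methanol should cleave the P–O bond, and the route is rejoined at 14.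

Step 12. The seven-membered ring is flexible, so facial selectivity of the carbonyl addition at C6 may be poor or reversed, and the β-alkoxide may undergo retro-aldol cleavage. The fallback sets out from 16 and exchanges the roles of the two new substituents. Wittig methylenation (Ph3P=CH2) should give the exocyclic alkene F4. Hydrogen-atom-transfer hydration (Mn(dpm)3 or Co(acac)2, PhSiH3, O2) forms the tertiary C6 radical only from the 1,1-disubstituted alkene. Oxygen is then trapped on the face that the carbonyl addition showed to be open, which in the reversed case is the β face required for C6–OH, and the route is rejoined at 17.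

Step 14. The branched Grignard reagent may enolise the ketone towards C3a, with loss of the trans ring fusion or recovery of 18, or reduce the carbonyl by β-hydride transfer. The fallback sets out from 18 and uses an sp2 nucleophile that has no β-hydride and is less basic. 2-Propenylmagnesium bromide/CeCl3 should add with the same facial preference to the isopropenyl carbinol F5. Hydrogenation with (Ph3P)3RhCl/H2 should then reduce the unhindered 1,1-disubstituted alkene in preference to the C1=C2 bond, which is flanked by two quaternary carbons, and the route is rejoined at 19.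

**Further compounds**

F1 | step 9 | C3α diphenylphosphinite of 11 | C1=C[C@@H](OP(c3ccccc3)c4ccccc4)C2=CC=C(OC)C=C[C@@]12C
F2 | step 9 | C4α catechol boronate of the C3α diphenylphosphinite (H-3aα) | C1=C[C@@H](OP(c3ccccc3)c4ccccc4)[C@@H]2[C@@H](B5Oc6ccccc6O5)C=C(OC)C=C[C@@]12C
F3 | step 9 | C3α diphenylphosphinate of diol 14 | C1=C[C@@H](OP(=O)(c3ccccc3)c4ccccc4)[C@@H]2[C@@H](O)C=C(OC)C=C[C@@]12C
F4 | step 12 | 8aβ-methyl-6-methylidene-3,3a,4,5,6,7,8,8a-octahydroazulene-3α,4α-diol | C1=C[C@@H](O)[C@@H]2[C@@H](O)CC(=C)CC[C@@]12C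
F5 | step 14 | 6α,8aβ-dimethyl-3α-(prop-1-en-2-yl)-3,3a,4,5,6,7,8,8a-octahydroazulene-3β,4α,6β-triol | C1=C[C@@](O)(C(C)=C)[C@@H]2[C@@H](O)C[C@](C)(O)CC[C@@]12C
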